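**Strategy.** Ring A (C1, C10–C14; briarane numbering) carries its two ten-ring bonds, C1–C2 and C10–C9, trans on adjacent carbons, and C2 and C9 both bear oxygen. The route therefore ties C2, as a methacrylate carbonyl, to the oxygen on C9 of a dienyl carbinol and lets a thermal intramolecular Diels–Alder reaction of the 2-silyloxy-diene close ring A: C13–C14 and C1–C10 form together, quaternary C1 and C10 are set, and a trans-fused γ-lactone results. The precursor is an acyclic triene ester from glyceraldehyde. The lactone is later opened by an acetylide (C3–C6), a malate-derived dioxolanone brings C7, C8 and C17–C19, and a chromium chloroallylation closes the ten-membered ring.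

Key step: step 6

Remark 1: atoms carry briarane numbers (C1 quaternary carbon, C2–C9 the other ten-ring carbons, C10 ring-fusion CH, C11–C14 the rest of ring A, C15 methyl on C1, C16 exocyclic CH2, C17/C18/C19 lactone CH, its methyl and its C=O, C20 methyl on C11). C8a is the glyceraldehyde carbon excised in step 13. "Ring A enol ether" means C1(C15)–C14H2–C13H2–C12(OTBS)=C11(C20)–C10H. "East arm" means C3≡C4–C5[=(E)-C6HCl]–C16H2OTBS.

Remark 2 (assumption): the C5=C6 geometry made in step 8 is erased when the allylchromium forms in step 26, so the (E) isomer is carried only to have single compounds; hydroxy aldehyde 18 is expected to rest as its lactol and is drawn in the open form.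

Step 1
Reactants: 1 (R)-2,2-dimethyl-1,3-dioxolane-4-carbaldehyde; 2 3-(triphenylphosphoranylidene)butan-2-one
Product: 3 (3E)-4-[(4S)-2,2-dimethyl-1,3-dioxolan-4-yl]-3-methylbut-3-en-2-one
Conditions: CH2Cl2, 40 °C
Reagents that add atoms: none
Why: Wittig olefination with a stabilised, α-branched ylide should give the (E)-trisubstituted enone (C10=C11) without touching the α-oxygenated stereocentre (C9).

Step 2
Reactants: 3 (3E)-4-[(4S)-2,2-dimethyl-1,3-dioxolan-4-yl]-3-methylbut-3-en-2-one
Product: 4 (3E,5S)-5,6-dihydroxy-3-methylhex-3-en-2-one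
Conditions: AcOH/H2O 4:1, 40 °C
Reagents that add atoms: none
Why: Acid hydrolysis of the acetonide frees the 1,2-diol; no bond to the stereocentre is broken.

Step 3
Reactants: 4 (3E,5S)-5,6-dihydroxy-3-methylhex-3-en-2-one
Product: 5 (2S,3E)-2-hydroxy-4-methyl-5-oxohex-3-en-1-yl 2,2-dimethylpropanoate
Conditions: t-BuCOCl, pyridine, CH2Cl2, −20 °C
Reagents that add atoms: pivaloyl chloride CC(C)(C)C(Cl)=O
Why: The bulky acyl chloride should acylate the primary hydroxyl selectively over the allylic secondary one.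

Step 4
Reactants: 5 (2S,3E)-2-hydroxy-4-methyl-5-oxohex-3-en-1-yl 2,2-dimethylpropanoate; 6 2-methylprop-2-enoyl chloride
Product: 7 (2S,3E)-1-[(2,2-dimethylpropanoyl)oxy]-4-methyl-5-oxohex-3-en-2-yl 2-methylprop-2-enoate
Conditions: Et3N, DMAP (cat.), CH2Cl2, 0 °C
Reagents that add atoms: none
Why: DMAP-catalysed esterification of the remaining secondary alcohol installs the tether that carries C1, C2, C14 and C15.

Step 5
Reactants: 7 (2S,3E)-1-[(2,2-dimethylpropanoyl)oxy]-4-methyl-5-oxohex-3-en-2-yl 2-methylprop-2-enoate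
Product: 8 (2S,3E)-5-{[tert-butyl(dimethyl)silyl]oxy}-1-[(2,2-dimethylpropanoyl)oxy]-4-methylhexa-3,5-dien-2-yl 2-methylprop-2-enoate
Conditions: TBSOTf, Et3N, CH2Cl2, −78 to 0 °C
Reagents that add atoms: tert-butyldimethylsilyl triflate CC(C)(C)[Si](C)(C)OS(=O)(=O)C(F)(F)F
Why: Soft enolisation of the methyl ketone should give the cross-conjugated 2-silyloxy-diene; the esters are not enolised under these conditions.

Step 6
Reactants: 8 (2S,3E)-5-{[tert-butyl(dimethyl)silyl]oxy}-1-[(2,2-dimethylpropanoyl)oxy]-4-methylhexa-3,5-dien-2-yl 2-methylprop-2-enoate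
Product: 9 [(1S,3aS,7aS)-6-{[tert-butyl(dimethyl)silyl]oxy}-3a,7-dimethyl-3-oxo-1,3,3a,4,5,7a-hexahydro-2-benzofuran-1-yl]methyl 2,2-dimethylpropanoate (trans-fused γ-lactone; 3a = C1, 7a = C10, position 1 = C9)
Conditions: toluene (0.005 M), BHT (cat.), 160 °C, sealed tube
Reagents that add atoms: none
Why: On heating, the s-cis 2-silyloxy-diene (C13=C12–C11=C10) and the tethered methacrylate C14=C1 should combine in a concerted, asynchronous, normal-demand [4+2] cycloaddition, the nucleophilic terminus C13 bonding to the β-carbon C14 and C10 to C1. The closest known reaction type is the ester-tethered intramolecular Diels–Alder reaction of pentadienyl acrylates. Ring A is closed by the [4+2] union itself, and the five-membered lactone (C1, C2, O, C9, C10) is closed as the tether ring with the ester bridge exo (anti to the diene), which gives the trans ring fusion, i.e. C2 and C9 trans on ring A with the C15 methyl endo. C10 and C1 are set by the C9 stereocentre: allylic 1,3-strain with the C11 methyl holds H9 in the diene plane, so the ester oxygen delivers the dienophile to one diene face while the CH2OPiv group points to the other. The step needs exo (trans-fused) over endo (cis-fused) cyclisation and high π-facial selectivity; the cis substituent on C11 penalises the bent endo tether, and the three-atom tether fixes the regiochemistry, which the silyloxy polarisation reinforces.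

Step 7
Reactants: 10 2-{[tert-butyl(dimethyl)silyl]oxy}-N-methoxy-N-methylacetamide; 11 ethynyl(trimethyl)silane
Product: 12 1-{[tert-butyl(dimethyl)silyl]oxy}-4-(trimethylsilyl)but-3-yn-2-one
Conditions: 11, n-BuLi, THF, −78 °C; then 10, −78 to 0 °C
Reagents that add atoms: none
Why: Acylation of the lithium acetylide by the Weinreb amide should stop at the ynone because the chelated tetrahedral intermediate survives until work-up.

Step 8
Reactants: 12 1-{[tert-butyl(dimethyl)silyl]oxy}-4-(trimethylsilyl)but-3-yn-2-one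
Product: 13 tert-butyl{[(2E)-3-chloro-2-[(trimethylsilyl)ethynyl]prop-2-en-1-yl]oxy}dimethylsilane
Conditions: Ph3PCH2Cl+ Cl−, NaN(SiMe3)2, THF, −78 to 0 °C; chromatographic separation of the alkene isomers
Reagents that add atoms: (chloromethyl)triphenylphosphonium chloride ClC[P+](c1ccccc1)(c1ccccc1)c1ccccc1.[Cl-]
Why: Wittig chloromethylenation of the ynone carbonyl should give both chloroalkene isomers, of which the (E) isomer is taken on (see Remark 2).

Step 9
Reactants: 13 tert-butyl{[(2E)-3-chloro-2-[(trimethylsilyl)ethynyl]prop-2-en-1-yl]oxy}dimethylsilane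
Product: 14 tert-butyl{[(2E)-2-(chloromethylidene)but-3-yn-1-yl]oxy}dimethylsilane
Conditions: K2CO3 (cat.), MeOH, 0 °C
Reagents that add atoms: none
Why: Methanolysis cleaves only the alkynyl C–Si bond; the silyl ether and the vinyl chloride are stable to these conditions.

Step 10
Reactants: 9 trans-fused γ-lactone; 14 tert-butyl{[(2E)-2-(chloromethylidene)but-3-yn-1-yl]oxy}dimethylsilane
Product: 15 hydroxy ynone: ring A enol ether (1S,10S); C1 bears C2(=O)–east arm; C10 bears (S)-C9H(OH)–C8aH2OPiv
Conditions: 14, LiN(i-Pr)2, THF, −78 °C; then 9, −78 °C; H2O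
Reagents that add atoms: none
Why: The lithium acetylide should add once to the strained lactone carbonyl (the hindered pivalate is slower), and collapse of the lithium hemiketal on work-up opens the temporary ring and makes the C2–C3 bond.

Step 11
Reactants: 15 hydroxy ynone
Product: 16 propargylic diol: as 15 with C2H(OH), new centre (2S); C1, C9, C10 unchanged
Conditions: Ru[(S,S)-TsDPEN](p-cymene) (5 mol %), i-PrOH, rt
Reagents that add atoms: none
Why: Asymmetric transfer hydrogenation of alkynyl ketones is reagent-controlled, the alkyne taking the place of the aryl group in the usual model, so the (S,S) catalyst should deliver the (2S) carbinol (2R in the target once C3 is an alkene carbon).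

Step 12
Reactants: 16 propargylic diol
Product: 17 triol: as 16 with C8aH2OH
Conditions: i-Bu2AlH (5 equiv), CH2Cl2, −78 °C; aq. potassium sodium tartrate
Reagents that add atoms: none
Why: Low-temperature hydride cleavage of the pivalate leaves the silyl enol ether, silyl ether, alkyne and vinyl chloride untouched.

Step 13
Reactants: 17 triol
Product: 18 hydroxy aldehyde (lactol): ring A enol ether; C1 bears (S)-C2H(OH)–east arm; C10 bears C9HO
Conditions: NaIO4 on silica gel, CH2Cl2/H2O, rt
Reagents that add atoms: none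
Why: Periodate glycol cleavage excises C8a and unveils the C9 aldehyde under neutral conditions that should not epimerise C10; the product should rest as the five-membered lactol with the C2 hydroxyl.

Step 14
Reactants: 19 dimethyl (2S)-2-hydroxybutanedioate
Product: 20 dimethyl (2S,3R)-2-hydroxy-3-methylbutanedioate
Conditions: LiN(i-Pr)2 (2.2 equiv), THF, −78 to −20 °C; MeI
Reagents that add atoms: iodomethane CI
Why: Fráter–Seebach alkylation of the chelated alkoxide enolate should place the methyl group anti to the alkoxide, giving the (2S,3R) isomer (C8 and C17).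

Step 15
Reactants: 20 dimethyl (2S,3R)-2-hydroxy-3-methylbutanedioate
Product: 21 (2S,3R)-2-hydroxy-3-methylbutanedioic acid
Conditions: KOH, H2O/MeOH, rt; then aq. HCl
Reagents that add atoms: potassium hydroxide [K+].[OH-]
Why: Saponification of both esters at room temperature; the C3 stereocentre bears no good leaving group and should not epimerise.

Step 16
Reactants: 21 (2S,3R)-2-hydroxy-3-methylbutanedioic acid
Product: 22 (2R)-2-[(2S,4S)-2-tert-butyl-5-oxo-1,3-dioxolan-4-yl]propanoic acid
Conditions: t-BuCHO, TsOH (cat.), H2SO4 (cat.), pentane, reflux, water separator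
Reagents that add atoms: pivalaldehyde CC(C)(C)C=O
Why: Acetalisation of the α-hydroxy acid end gives the cis-2,5-disubstituted dioxolanone, whose acetal centre stores the C8 configuration for the later enolate step.

Step 17
Reactants: 22 (2R)-2-[(2S,4S)-2-tert-butyl-5-oxo-1,3-dioxolan-4-yl]propanoic acid
Product: 23 tert-butyl (2R)-2-[(2S,4S)-2-tert-butyl-5-oxo-1,3-dioxolan-4-yl]propanoate
Conditions: Cl3CC(=NH)O-t-Bu, BF3·OEt2 (cat.), CH2Cl2/cyclohexane, rt
Reagents that add atoms: tert-butyl 2,2,2-trichloroacetimidate CC(C)(C)OC(=N)C(Cl)(Cl)Cl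
Why: Mild imidate tert-butylation of the free acid gives an ester that resists attack by neighbouring alkoxides until step 27.

Step 18
Reactants: 18 hydroxy aldehyde (lactol); 23 tert-butyl (2R)-2-[(2S,4S)-2-tert-butyl-5-oxo-1,3-dioxolan-4-yl]propanoate
Product: 24 aldol adduct: as 18 with C9H(OH) bonded to C8 of the dioxolanone; new centres (8R,9R); C17 (R); acetal carbon (S)
Conditions: 23, LiN(i-Pr)2, THF, −78 °C; 18 pre-treated with LiN(SiMe3)2 (1 equiv), −78 °C; mix, −78 to −50 °C; AcOH
Reagents that add atoms: none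
Why: In this self-regenerating dioxolanone aldol the lithium lactolate opens to the aldehyde, the enolate is attacked anti to its tert-butyl group (C9 replaces H8 with retention), and a Zimmerman–Traxler chair with Felkin–Anh approach anti to quaternary C1 should give the (9R) carbinol.

Step 19
Reactants: 24 aldol adduct
Product: 26 α-hydroxy aldehyde triol: C7HO on C8(OH); C2–OH and C9–OH free, via dioxolane hemiacetal 25 (not isolated)
Conditions: i-Bu2AlH (4 equiv), CH2Cl2, −78 °C; MeOH, aq. potassium sodium tartrate, rt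
Reagents that add atoms: none
Why: The activated dioxolanone carbonyl should be reduced to the hemiacetal, which on work-up loses pivalaldehyde to free the C7 aldehyde and the C8 hydroxyl, while the tert-butyl ester is much slower at −78 °C.

Step 20
Reactants: 26 α-hydroxy aldehyde triol
Product: 27 diacetate: as 26 with C2–OAc and C9–OAc
Conditions: Ac2O, pyridine, DMAP (cat.), CH2Cl2, 0 °C to rt
Reagents that add atoms: acetic anhydride CC(=O)OC(C)=O
Why: The two secondary alcohols are acetylated (the two acetates of the target) while the tertiary C8 hydroxyl should not react.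

Step 21
Reactants: 27 diacetate
Product: 28 α-silyloxy ketone: C12=O, C11(OTBS)(CH3), new centre (11S)
Conditions: DMDO (1.1 equiv), acetone/CH2Cl2, −78 to −20 °C
Reagents that add atoms: dimethyldioxirane CC1(C)OO1
Why: Rubottom oxidation: the electron-rich enol ether should be epoxidised far faster than the chloro-enyne, from the face opposite the axial C15 methyl and the C9 arm, and silyl migration gives the α-silyloxy ketone.

Step 22
Reactants: 28 α-silyloxy ketone
Product: 29 enone: C12(=O)–C13H=C14H
Conditions: IBX (2-iodoxybenzoic acid), DMSO/fluorobenzene, 70 °C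
Reagents that add atoms: none
Why: IBX dehydrogenation of the ketone can only occur toward C13–C14 because C11 is quaternary and the C7 aldehyde has no α-hydrogen.

Step 23
Reactants: 29 enone
Product: 30 (3Z)-diene: C2–C3H=C4H–C5[=(E)-C6HCl]–C16H2OTBS
Conditions: H2 (1 atm), Pd/CaCO3 poisoned with Pb(OAc)2, quinoline, EtOAc, rt
Reagents that add atoms: none
Why: Lindlar semi-hydrogenation adds H2 syn to the alkyne and should give the (3Z)-alkene without reducing the enone or the vinyl chloride.

Step 24
Reactants: 30 (3Z)-diene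
Product: 31 allylic alcohol: C16H2OH and C11–OH free
Conditions: HF·pyridine, pyridine, THF, 0 °C to rt
Reagents that add atoms: none
Why: Fluoride removes the primary allylic and the α-keto tertiary silyl ethers; acetates and the tert-butyl ester are stable.

Step 25
Reactants: 31 allylic alcohol
Product: 32 allylic bromide: C16H2Br
Conditions: NBS, Me2S, CH2Cl2, −20 to 0 °C
Reagents that add atoms: N-bromosuccinimide O=C1CCC(=O)N1Br
Why: Corey–Kim bromination converts only the primary allylic alcohol under neutral conditions that tolerate the aldehyde and the tertiary alcohols.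

Step 26
Reactants: 32 allylic bromide
Product: 33 ten-membered hydroxy ester: C6–C7 bond, C6–Cl (6S), C7–OH (7R), C5=C16 methylene, C19 tert-butyl ester
Conditions: CrCl2 (8 equiv), THF (0.002 M), 4 Å molecular sieves, rt
Reagents that add atoms: none
Why: Divalent chromium inserts into the allylic C–Br bond, and the γ-chloroallylchromium should add through its chlorine-bearing carbon C6 to the aldehyde in a chair-like Nozaki–Hiyama transition state (6,7-anti) on the face of the chromium-chelated α-alkoxy aldehyde that the tether from C9 can reach, which sets both centres and the C5=C16 methylene while closing the ring.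

Step 27
Reactants: 33 ten-membered hydroxy ester
Product: 35 CNP0188317.3 (target), via seco hydroxy acid 34 (not isolated)
Conditions: CF3CO2H, CH2Cl2, 0 °C
Reagents that add atoms: none
Why: Acidolysis of the tert-butyl ester frees the C19 acid, which should lactonise onto the C7 hydroxyl only, since the C9 oxygen is blocked as its acetate.

**Compound list**

1 | (R)-2,2-dimethyl-1,3-dioxolane-4-carbaldehyde | O=C[C@H]1COC(C)(C)O1 | starting material
2 | 3-(triphenylphosphoranylidene)butan-2-one | CC(=O)C(C)=P(c1ccccc1)(c1ccccc1)c1ccccc1 | starting material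
3 | (3E)-4-[(4S)-2,2-dimethyl-1,3-dioxolan-4-yl]-3-methylbut-3-en-2-one | CC(=O)/C(C)=C/[C@H]1COC(C)(C)O1 | intermediate
4 | (3E,5S)-5,6-dihydroxy-3-methylhex-3-en-2-one | CC(=O)/C(C)=C/[C@H](O)CO | intermediate
5 | (2S,3E)-2-hydroxy-4-methyl-5-oxohex-3-en-1-yl 2,2-dimethylpropanoate | CC(=O)/C(C)=C/[C@H](O)COC(=O)C(C)(C)C | intermediate
6 | 2-methylprop-2-enoyl chloride | C=C(C)C(Cl)=O | starting material
7 | (2S,3E)-1-[(2,2-dimethylpropanoyl)oxy]-4-methyl-5-oxohex-3-en-2-yl 2-methylprop-2-enoate | CC(=O)/C(C)=C/[C@H](OC(=O)C(C)=C)COC(=O)C(C)(C)C | intermediate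
8 | (2S,3E)-5-{[tert-butyl(dimethyl)silyl]oxy}-1-[(2,2-dimethylpropanoyl)oxy]-4-methylhexa-3,5-dien-2-yl 2-methylprop-2-enoate | C=C(O[Si](C)(C)C(C)(C)C)/C(C)=C/[C@H](OC(=O)C(C)=C)COC(=O)C(C)(C)C | intermediate
9 | [(1S,3aS,7aS)-6-{[tert-butyl(dimethyl)silyl]oxy}-3a,7-dimethyl-3-oxo-1,3,3a,4,5,7a-hexahydro-2-benzofuran-1-yl]methyl 2,2-dimethylpropanoate | O=C1O[C@H](COC(=O)C(C)(C)C)[C@H]2C(C)=C(O[Si](C)(C)C(C)(C)C)CC[C@]12C | intermediate
10 | 2-{[tert-butyl(dimethyl)silyl]oxy}-N-methoxy-N-methylacetamide | CON(C)C(=O)CO[Si](C)(C)C(C)(C)C | starting material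
11 | ethynyl(trimethyl)silane | C#C[Si](C)(C)C | starting material
12 | 1-{[tert-butyl(dimethyl)silyl]oxy}-4-(trimethylsilyl)but-3-yn-2-one | CC(C)(C)[Si](C)(C)OCC(=O)C#C[Si](C)(C)C | intermediate
13 | tert-butyl{[(2E)-3-chloro-2-[(trimethylsilyl)ethynyl]prop-2-en-1-yl]oxy}dimethylsilane | Cl/C=C(\C#C[Si](C)(C)C)CO[Si](C)(C)C(C)(C)C | intermediate
14 | tert-butyl{[(2E)-2-(chloromethylidene)but-3-yn-1-yl]oxy}dimethylsilane | Cl/C=C(\C#C)CO[Si](C)(C)C(C)(C)C | intermediate
15 | hydroxy ynone (1S,9S,10S): ring A enol ether, C1–C2(=O)–east arm, C10–C9H(OH)–C8aH2OPiv | C[C@]1(C(=O)C#C/C(CO[Si](C)(C)C(C)(C)C)=C\Cl)CCC(O[Si](C)(C)C(C)(C)C)=C(C)[C@@H]1[C@H](O)COC(=O)C(C)(C)C | intermediate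
16 | propargylic diol: as 15 with (2S)-C2H(OH) | C[C@]1([C@H](O)C#C/C(CO[Si](C)(C)C(C)(C)C)=C\Cl)CCC(O[Si](C)(C)C(C)(C)C)=C(C)[C@@H]1[C@H](O)COC(=O)C(C)(C)C | intermediate
17 | triol: as 16 with C8aH2OH | C[C@]1([C@H](O)C#C/C(CO[Si](C)(C)C(C)(C)C)=C\Cl)CCC(O[Si](C)(C)C(C)(C)C)=C(C)[C@@H]1[C@H](O)CO | intermediate
18 | hydroxy aldehyde (open form of the lactol): ring A enol ether, C1–(2S)-C2H(OH)–east arm, C10–C9HO | C[C@]1([C@H](O)C#C/C(CO[Si](C)(C)C(C)(C)C)=C\Cl)CCC(O[Si](C)(C)C(C)(C)C)=C(C)[C@@H]1C=O | intermediate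
19 | dimethyl (2S)-2-hydroxybutanedioate | COC(=O)C[C@H](O)C(=O)OC | starting material
20 | dimethyl (2S,3R)-2-hydroxy-3-methylbutanedioate | COC(=O)[C@H](C)[C@H](O)C(=O)OC | intermediate
21 | (2S,3R)-2-hydroxy-3-methylbutanedioic acid | OC(=O)[C@H](C)[C@H](O)C(=O)O | intermediate
22 | (2R)-2-[(2S,4S)-2-tert-butyl-5-oxo-1,3-dioxolan-4-yl]propanoic acid | OC(=O)[C@H](C)[C@@H]1O[C@H](C(C)(C)C)OC1=O | intermediate
23 | tert-butyl (2R)-2-[(2S,4S)-2-tert-butyl-5-oxo-1,3-dioxolan-4-yl]propanoate | CC(C)(C)OC(=O)[C@H](C)[C@@H]1O[C@H](C(C)(C)C)OC1=O | intermediate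
24 | aldol adduct: as 18 with (9R)-C9H(OH) bonded to (8R)-C8 of the 2-tert-butyl-5-oxo-1,3-dioxolane that carries the (17R)-CH(CH3)CO2t-Bu group | C[C@]1([C@H](O)C#C/C(CO[Si](C)(C)C(C)(C)C)=C\Cl)CCC(O[Si](C)(C)C(C)(C)C)=C(C)[C@@H]1[C@@H](O)[C@]2(O[C@H](C(C)(C)C)OC2=O)[C@@H](C)C(=O)OC(C)(C)C | intermediate
25 | dioxolane hemiacetal: as 24 with C7H(OH) in place of C7=O (either configuration at C7; aluminium-bound in the flask) | C[C@]1([C@H](O)C#C/C(CO[Si](C)(C)C(C)(C)C)=C\Cl)CCC(O[Si](C)(C)C(C)(C)C)=C(C)[C@@H]1[C@@H](O)[C@]2(O[C@H](C(C)(C)C)OC2O)[C@@H](C)C(=O)OC(C)(C)C | intermediate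
26 | α-hydroxy aldehyde triol: C8(OH)(C7HO)[(17R)-CH(CH3)CO2t-Bu] on (9R)-C9H(OH); C2–OH free | C[C@]1([C@H](O)C#C/C(CO[Si](C)(C)C(C)(C)C)=C\Cl)CCC(O[Si](C)(C)C(C)(C)C)=C(C)[C@@H]1[C@@H](O)[C@@](O)(C=O)[C@@H](C)C(=O)OC(C)(C)C | intermediate
27 | diacetate: as 26 with C2–OAc and C9–OAc | C[C@]1([C@H](OC(C)=O)C#C/C(CO[Si](C)(C)C(C)(C)C)=C\Cl)CCC(O[Si](C)(C)C(C)(C)C)=C(C)[C@@H]1[C@@H](OC(C)=O)[C@@](O)(C=O)[C@@H](C)C(=O)OC(C)(C)C | intermediate
28 | α-silyloxy ketone: as 27 with C12=O and (11S)-C11(OTBS)(CH3) | C[C@]1([C@H](OC(C)=O)C#C/C(CO[Si](C)(C)C(C)(C)C)=C\Cl)CCC(=O)[C@@](C)(O[Si](C)(C)C(C)(C)C)[C@@H]1[C@@H](OC(C)=O)[C@@](O)(C=O)[C@@H](C)C(=O)OC(C)(C)C | intermediate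
29 | enone: as 28 with C13=C14 | C[C@]1([C@H](OC(C)=O)C#C/C(CO[Si](C)(C)C(C)(C)C)=C\Cl)C=CC(=O)[C@@](C)(O[Si](C)(C)C(C)(C)C)[C@@H]1[C@@H](OC(C)=O)[C@@](O)(C=O)[C@@H](C)C(=O)OC(C)(C)C | intermediate
30 | (3Z)-diene: as 29 with C3H=C4H (Z) | C[C@]1([C@H](OC(C)=O)/C=C\C(CO[Si](C)(C)C(C)(C)C)=C/Cl)C=CC(=O)[C@@](C)(O[Si](C)(C)C(C)(C)C)[C@@H]1[C@@H](OC(C)=O)[C@@](O)(C=O)[C@@H](C)C(=O)OC(C)(C)C | intermediate
31 | allylic alcohol: as 30 with C16H2OH and C11–OH | C[C@]1([C@H](OC(C)=O)/C=C\C(CO)=C/Cl)C=CC(=O)[C@@](C)(O)[C@@H]1[C@@H](OC(C)=O)[C@@](O)(C=O)[C@@H](C)C(=O)OC(C)(C)C | intermediate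
32 | allylic bromide: as 31 with C16H2Br | C[C@]1([C@H](OC(C)=O)/C=C\C(CBr)=C/Cl)C=CC(=O)[C@@](C)(O)[C@@H]1[C@@H](OC(C)=O)[C@@](O)(C=O)[C@@H](C)C(=O)OC(C)(C)C | intermediate
33 | ten-membered hydroxy ester: target skeleton with C7–OH free and C19 as tert-butyl ester (6S,7R) | C=C1/C=C\[C@@H](OC(C)=O)[C@@]2(C)C=CC(=O)[C@@](C)(O)[C@@H]2[C@@H](OC(C)=O)[C@](O)([C@@H](C)C(=O)OC(C)(C)C)[C@@H](O)[C@H]1Cl | intermediate
34 | seco hydroxy acid: as 33 with C19O2H | C=C1/C=C\[C@@H](OC(C)=O)[C@@]2(C)C=CC(=O)[C@@](C)(O)[C@@H]2[C@@H](OC(C)=O)[C@](O)([C@@H](C)C(=O)O)[C@@H](O)[C@H]1Cl | intermediate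
35 | CNP0188317.3, (1S,2R,3Z,6S,7R,8R,9R,10S,11S,17R) | C=C1/C=C\[C@@H](OC(C)=O)[C@@]2(C)C=CC(=O)[C@@](C)(O)[C@@H]2[C@@H](OC(C)=O)[C@]2(O)[C@@H](C)C(=O)O[C@H]2[C@H]1Cl | target

**Step count.** Total: 27 steps. Longest linear sequence: 20 steps (steps 1–6, 10–13, 18–27).

**Steps most likely to fail**

Step 26. Ring closure may lose to intermolecular coupling or to simple reduction of the allylic bromide, and the allyl unit may reach the wrong face of the aldehyde. The fallback sets out from allylic alcohol 31 (step 25 is skipped) and comes back at 33. It replaces the stoichiometric chromium Barbier reaction by a catalytic umpolung allylation: Pd(PPh3)4 (zerovalent palladium) and Et3B in dilute THF should turn the allylic alcohol into a π-allylpalladium species and then into an allylborane, which adds to the aldehyde through a closed six-membered transition state. This fallback makes no new compound (F0).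

Step 6. The ester-tethered cycloaddition may be slow enough for the silyl dienol ether to be lost on heating, and exo/endo (trans/cis ring fusion) selection may be poor. The fallback sets out from enone ester 7 and comes back at 9. Pyrrolidine with catalytic AcOH in MeCN at 60 °C should convert the methyl ketone into a cross-conjugated 2-aminodiene, which is more electron-rich and should cyclise at lower temperature under the same allylic-strain control. Hydrolysis gives keto lactone F1. Thermodynamic silylation (TBSCl, NaI, Et3N, MeCN, 40 °C) then gives the tetrasubstituted enol ether 9.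

Step 18. The lactol may open reluctantly, the hindered aldehyde may enolise and epimerise at C10, the aldolate may revert, and facial selection at C9 may be insufficient. The fallback sets out from 18 and comes back at 24. Oxidation of the lactol with Ag2CO3 on Celite gives γ-lactone F2. Claisen-type acylation of the lithium enolate of 23 by F2, again anti to the tert-butyl group, gives β-keto dioxolanone F3. C9 is then set by hydride delivery to the C9 ketone (Zn(BH4)2, chelation with O8, or a bulky borohydride if the other face is needed) instead of by C–C bond formation, to give 24.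

**Further compounds**

F0 | step 26 | none | none
F1 | step 6 | [(1S,3aS,7aS)-3a,7-dimethyl-3,6-dioxooctahydro-2-benzofuran-1-yl]methyl 2,2-dimethylpropanoate (both epimers at the CH(CH3) carbon) | O=C1O[C@H](COC(=O)C(C)(C)C)[C@H]2C(C)C(=O)CC[C@]12C
F2 | step 18 | γ-lactone of 18: C9(=O)–O–C2 bridge, trans-fused to the ring A enol ether, C2 bearing the east arm; C1, C2, C10 as in 18 | O=C1O[C@H](C#C/C(CO[Si](C)(C)C(C)(C)C)=C\Cl)[C@@]2(C)CCC(O[Si](C)(C)C(C)(C)C)=C(C)[C@H]12
F3 | step 18 | β-keto dioxolanone: as 24 with C9=O in place of C9H(OH) | C[C@]1([C@H](O)C#C/C(CO[Si](C)(C)C(C)(C)C)=C\Cl)CCC(O[Si](C)(C)C(C)(C)C)=C(C)[C@@H]1C(=O)[C@]2(O[C@H](C(C)(C)C)OC2=O)[C@@H](C)C(=O)OC(C)(C)C
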